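**Retrosynthetic overview**

1. Target 19 comes from its bis-MOM ether 18 by cleavage of the two aryl O–CH2OMe acetals; 19 has no stereocentre.
2. The strategy rests on C-1 of the propane-1,3-dione, the carbonyl carbon bonded to ring A (the 4-hydroxy-2-methoxy-3-prenylphenyl ring). It lies 1,3 to the ring B carbonyl C-3 across methylene C-2, so it is the β-carbon of the retrochalcone enone C-3(=O)–C-2=C-1. Its oxygen is therefore delivered to that C=C: 18 from oxirane 17 by isomerisation, and 17 from (E)-enone 14 plus hydrogen peroxide 15.
3. Enone 14 comes from aldehyde 9 and methyl ketone 12 (C-1–C-2 bond by Claisen–Schmidt condensation).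
4. Each prenyl group comes from an ortho-allyl group by cross-metathesis with 2-methyl-2-butene 8. The ring A allyl group is placed at C-3 by a chelation-guided aromatic Claisen rearrangement of the 4-O-allyl ether of 1; ring B starts from allylphenol 10.
5. Ring order: both benzene rings are bought. The only ring closed is the oxirane (step 9), and it is opened again in step 10.

Key step: step 9

Remark: the target is drawn as the diketo tautomer and is expected to exist largely as its chelated enol.
Remark: 1-(3-allyl-4-hydroxyphenyl)ethanone 10 is taken as a purchasable compound.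

**Route**

Step 1
Reactants: 1 2,4-dihydroxybenzaldehyde; 2 allyl bromide (3-bromoprop-1-ene)
Product: 3 4-(allyloxy)-2-hydroxybenzaldehyde
Conditions: K2CO3 (1.0 equiv), acetone, reflux
Reagents that add atoms: none
Why: Williamson etherification; the 2-OH is held in a hydrogen bond to the aldehyde and is the less acidic site, so with one equivalent of weak base only the 4-phenoxide should be allylated.

Step 2
Reactants: 3 4-(allyloxy)-2-hydroxybenzaldehyde
Product: 5 3-allyl-2,4-dihydroxybenzaldehyde, via ortho-dienone 4 (not isolated)
Conditions: N,N-diethylaniline, 200 °C, argon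
Reagents that add atoms: none
Why: Aromatic Claisen rearrangement ([3,3] shift, then enolisation of 4); the chelated 2-hydroxy aldehyde localises double-bond character between C-3 and C-4, which should send the allyl group to C-3 between the two oxygens and not to C-5, as is known for 4-allyloxy-2-hydroxyaryl carbonyl compounds.

Step 3
Reactants: 5 3-allyl-2,4-dihydroxybenzaldehyde
Product: 6 3-allyl-2-hydroxy-4-(methoxymethoxy)benzaldehyde
Conditions: MOMCl (1.1 equiv), K2CO3, acetone, 0 °C to rt
Reagents that add atoms: chloromethyl methyl ether (MOMCl), COCCl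
Why: O-alkylation of a phenoxide to a mixed acetal; the free, more acidic 4-OH should react while the chelated 2-OH is left for the next step.

Step 4
Reactants: 6 3-allyl-2-hydroxy-4-(methoxymethoxy)benzaldehyde
Product: 7 3-allyl-2-methoxy-4-(methoxymethoxy)benzaldehyde
Conditions: MeI, K2CO3, DMF, 40 °C
Reagents that add atoms: iodomethane (MeI), CI
Why: Williamson methylation; in a dipolar aprotic solvent the remaining chelated phenol is ionised and methylated, and the aldehyde, allyl group and MOM acetal are inert.

Step 5
Reactants: 7 3-allyl-2-methoxy-4-(methoxymethoxy)benzaldehyde; 8 2-methyl-2-butene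
Product: 9 2-methoxy-4-(methoxymethoxy)-3-(3-methylbut-2-enyl)benzaldehyde
Conditions: 8 (excess), second-generation Grubbs catalyst (H2IMes)(PCy3)Cl2Ru=CHPh (3 mol%), CH2Cl2, 40 °C, sealed vessel
Reagents that add atoms: none
Why: Olefin cross-metathesis; the terminal allyl alkene exchanges its CH2 end for the isopropylidene unit of 8 with loss of propene, the trisubstituted product does not react further, and the ruthenium carbene tolerates aldehyde and acetal.

Step 6
Reactants: 10 1-(3-allyl-4-hydroxyphenyl)ethanone
Product: 11 1-[3-allyl-4-(methoxymethoxy)phenyl]ethanone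
Conditions: MOMCl (1.2 equiv), K2CO3, acetone, rt
Reagents that add atoms: chloromethyl methyl ether (MOMCl), COCCl
Why: O-alkylation of the acidic para-acyl phenoxide gives the base-stable MOM acetal needed for steps 8 and 9.

Step 7
Reactants: 11 1-[3-allyl-4-(methoxymethoxy)phenyl]ethanone; 8 2-methyl-2-butene
Product: 12 1-[4-(methoxymethoxy)-3-(3-methylbut-2-enyl)phenyl]ethanone
Conditions: 8 (excess), second-generation Grubbs catalyst (H2IMes)(PCy3)Cl2Ru=CHPh (3 mol%), CH2Cl2, 40 °C, sealed vessel
Reagents that add atoms: none
Why: Olefin cross-metathesis as in step 5; the aryl methyl ketone and the MOM ether are tolerated and propene is lost.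

Step 8
Reactants: 9 2-methoxy-4-(methoxymethoxy)-3-(3-methylbut-2-enyl)benzaldehyde; 12 1-[4-(methoxymethoxy)-3-(3-methylbut-2-enyl)phenyl]ethanone
Product: 14 (E)-3-[2-methoxy-4-(methoxymethoxy)-3-(3-methylbut-2-enyl)phenyl]-1-[4-(methoxymethoxy)-3-(3-methylbut-2-enyl)phenyl]prop-2-en-1-one, via aldol adduct 13 (not isolated)
Conditions: KOH (aq., 3 equiv), EtOH, rt
Reagents that add atoms: none
Why: Claisen–Schmidt condensation; aldehyde 9 has no α-hydrogen, so only the enolate of 12 forms, and adduct 13 loses water by an E1cB path to the conjugated, thermodynamically favoured (E)-enone; MOM ethers and prenyl groups are stable to hydroxide.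

Step 9
Reactants: 14 (E)-3-[2-methoxy-4-(methoxymethoxy)-3-(3-methylbut-2-enyl)phenyl]-1-[4-(methoxymethoxy)-3-(3-methylbut-2-enyl)phenyl]prop-2-en-1-one; 15 hydrogen peroxide
Product: 17 rac-[(2R,3S)-3-[2-methoxy-4-(methoxymethoxy)-3-(3-methylbut-2-enyl)phenyl]oxiran-2-yl]-[4-(methoxymethoxy)-3-(3-methylbut-2-enyl)phenyl]methanone (trans; the 2R,3S enantiomer drawn), via hydroperoxy enolate 16 (not isolated)
Conditions: 30% aq. H2O2 (5 equiv), 2 M aq. NaOH (1.5 equiv), MeOH–THF 1:1, 0 °C to rt
Reagents that add atoms: none
Why: Weitz–Scheffer nucleophilic epoxidation, the standard oxidation of chalcones: hydroperoxide anion adds to the β-carbon of the enone (the future ring A carbonyl carbon C-1) to give enolate 16, whose α-carbon then attacks the proximal peroxide oxygen and expels hydroxide. The oxirane is closed in a 3-exo-tet mode (intramolecular SN2 at oxygen), forming the C-1–O bond that is kept and a C-2–O bond that is given up again in step 10. The two new stereocentres (C-2 and C-3 of the oxirane) are related by the (E)-alkene and by free rotation in 16, which lets the ring close with the aroyl and aryl groups anti, so the trans racemate should result; no absolute control is needed because both centres are erased in step 10. The step needs chemoselectivity among three C=C bonds: hydroperoxide is a nucleophilic oxidant and should attack only the electron-poor conjugated alkene, leaving the two electron-rich trisubstituted prenyl alkenes that a peracid would oxidise first. Both phenols are capped as base-stable MOM ethers, so no phenoxide deactivates the enone or opens a Dakin-type path, and the ketone ring has no ortho-hydroxyl, so Algar–Flynn–Oyamada closure to a flavonol cannot compete. The donor-substituted ring A lowers the electrophilicity of the β-carbon, which is answered by excess oxidant and a longer reaction time.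

Step 10
Reactants: 17 rac-[(2R,3S)-3-[2-methoxy-4-(methoxymethoxy)-3-(3-methylbut-2-enyl)phenyl]oxiran-2-yl]-[4-(methoxymethoxy)-3-(3-methylbut-2-enyl)phenyl]methanone
Product: 18 1-[2-methoxy-4-(methoxymethoxy)-3-(3-methylbut-2-enyl)phenyl]-3-[4-(methoxymethoxy)-3-(3-methylbut-2-enyl)phenyl]propane-1,3-dione
Conditions: Pd(PPh3)4 (5 mol%), Ph2PCH2CH2PPh2 (5 mol%), toluene, 80–100 °C, argon
Reagents that add atoms: none
Why: Isomerisation of an α,β-epoxy ketone to a β-diketone under zerovalent palladium and bisphosphine catalysis; the metal should open the oxirane C-2–O bond next to the carbonyl, a hydride then passes from C-3 to C-2 through the metal and the catalyst is released, leaving the oxygen on the ring A carbon as a ketone, while prenyl alkenes and MOM ethers are inert to this catalyst.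

Step 11
Reactants: 18 1-[2-methoxy-4-(methoxymethoxy)-3-(3-methylbut-2-enyl)phenyl]-3-[4-(methoxymethoxy)-3-(3-methylbut-2-enyl)phenyl]propane-1,3-dione
Product: 19 1-[4-hydroxy-2-methoxy-3-(3-methylbut-2-enyl)phenyl]-3-[4-hydroxy-3-(3-methylbut-2-enyl)phenyl]propane-1,3-dione
Conditions: HCl (0.5 M) in MeOH, rt to 40 °C
Reagents that add atoms: none
Why: Acid-catalysed acetal solvolysis (transacetalisation to methanol) frees both phenols; dilute acid near room temperature is chosen so that the ortho-prenyl phenols do not cyclise to 2,2-dimethylchromans, and with a 2-methoxy group on ring A there is no ortho-hydroxyl for flavone closure.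

**Compound list**

1 | 2,4-dihydroxybenzaldehyde | O=Cc1ccc(O)cc1O | starting material
2 | allyl bromide (3-bromoprop-1-ene) | C=CCBr | starting material
3 | 4-(allyloxy)-2-hydroxybenzaldehyde | O=Cc1ccc(OCC=C)cc1O | intermediate
4 | 3-allyl-2-hydroxy-4-oxocyclohexa-1,5-diene-1-carbaldehyde (ortho-dienone, racemic) | O=CC1=C(O)C(CC=C)C(=O)C=C1 | intermediate (not isolated)
5 | 3-allyl-2,4-dihydroxybenzaldehyde | O=Cc1ccc(O)c(CC=C)c1O | intermediate
6 | 3-allyl-2-hydroxy-4-(methoxymethoxy)benzaldehyde | O=Cc1ccc(OCOC)c(CC=C)c1O | intermediate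
7 | 3-allyl-2-methoxy-4-(methoxymethoxy)benzaldehyde | O=Cc1ccc(OCOC)c(CC=C)c1OC | intermediate
8 | 2-methyl-2-butene | CC=C(C)C | starting material
9 | 2-methoxy-4-(methoxymethoxy)-3-(3-methylbut-2-enyl)benzaldehyde | O=Cc1ccc(OCOC)c(CC=C(C)C)c1OC | intermediate
10 | 1-(3-allyl-4-hydroxyphenyl)ethanone | CC(=O)c1ccc(O)c(CC=C)c1 | starting material
11 | 1-[3-allyl-4-(methoxymethoxy)phenyl]ethanone | CC(=O)c1ccc(OCOC)c(CC=C)c1 | intermediate
12 | 1-[4-(methoxymethoxy)-3-(3-methylbut-2-enyl)phenyl]ethanone | CC(=O)c1ccc(OCOC)c(CC=C(C)C)c1 | intermediate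
13 | racemic 3-hydroxy-3-[2-methoxy-4-(methoxymethoxy)-3-(3-methylbut-2-enyl)phenyl]-1-[4-(methoxymethoxy)-3-(3-methylbut-2-enyl)phenyl]propan-1-one (aldol adduct) | COCOc1ccc(C(O)CC(=O)c2ccc(OCOC)c(CC=C(C)C)c2)c(OC)c1CC=C(C)C | intermediate (not isolated)
14 | (E)-3-[2-methoxy-4-(methoxymethoxy)-3-(3-methylbut-2-enyl)phenyl]-1-[4-(methoxymethoxy)-3-(3-methylbut-2-enyl)phenyl]prop-2-en-1-one | COCOc1ccc(/C=C/C(=O)c2ccc(OCOC)c(CC=C(C)C)c2)c(OC)c1CC=C(C)C | intermediate
15 | hydrogen peroxide | OO | starting material
16 | sodium (Z)-3-hydroperoxy-3-[2-methoxy-4-(methoxymethoxy)-3-(3-methylbut-2-enyl)phenyl]-1-[4-(methoxymethoxy)-3-(3-methylbut-2-enyl)phenyl]prop-1-en-1-olate (racemic at the hydroperoxy carbon) | [Na+].[O-]/C(=C\C(OO)c1ccc(OCOC)c(CC=C(C)C)c1OC)c1ccc(OCOC)c(CC=C(C)C)c1 | intermediate (not isolated)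
17 | rac-[(2R,3S)-3-[2-methoxy-4-(methoxymethoxy)-3-(3-methylbut-2-enyl)phenyl]oxiran-2-yl]-[4-(methoxymethoxy)-3-(3-methylbut-2-enyl)phenyl]methanone (trans racemate; 2R,3S enantiomer drawn) | O=C(c1ccc(OCOC)c(CC=C(C)C)c1)[C@@H]2O[C@H]2c1ccc(OCOC)c(CC=C(C)C)c1OC | intermediate
18 | 1-[2-methoxy-4-(methoxymethoxy)-3-(3-methylbut-2-enyl)phenyl]-3-[4-(methoxymethoxy)-3-(3-methylbut-2-enyl)phenyl]propane-1,3-dione | COCOc1ccc(C(=O)CC(=O)c2ccc(OCOC)c(CC=C(C)C)c2)c(OC)c1CC=C(C)C | intermediate
19 | 1-[4-hydroxy-2-methoxy-3-(3-methylbut-2-enyl)phenyl]-3-[4-hydroxy-3-(3-methylbut-2-enyl)phenyl]propane-1,3-dione (CNP0167758.0) | COc1c(C(=O)CC(=O)c2ccc(O)c(CC=C(C)C)c2)ccc(O)c1CC=C(C)C | target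

**Step count and risks**

Total step count: 11. Longest linear sequence: 9 steps (steps 1–5 and 8–11, from 1 to 19); steps 6 and 7 form the convergent ring B branch.

The three steps most likely to fail:

Step 10 (palladium-catalysed isomerisation). Ionisation of the benzylic C-3–O bond, strongly assisted by the ortho-methoxy and para-alkoxy donors of ring A, may outrun the catalyst at 80–100 °C and divert material into a Meinwald-type 1,2-shift. Turnover may also stall after ring opening. The fallback replaces the isomerisation by a reduction followed by an oxidation. It sets out from 17: SmI2 (divalent samarium, 2.2 equiv) in THF–MeOH at −78 °C should cleave the C-2–O bond next to the ketone and give β-hydroxy ketone 13. Oxidation of 13 with 2-iodoxybenzoic acid in EtOAc at 75 °C should give the β-diketone, and the route is rejoined at 18. This detour makes no compound outside the list (F0).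

Step 9 (key epoxidation). Conjugate addition of hydroperoxide may be too slow because ring A donates into the enone. Hydroxide may cause retro-aldol cleavage, or the acid-labile benzylic oxirane may open during isolation (neutral work-up and base-washed silica are planned). The fallback builds the diketone by a crossed Claisen condensation, bringing the ring A carbon in at the carboxylic oxidation level. It sets out from 9: Pinnick oxidation (NaClO2, NaH2PO4, 8 as chlorine scavenger, t-BuOH–H2O, rt) should give 2-methoxy-4-(methoxymethoxy)-3-(3-methylbut-2-enyl)benzoic acid F1. Methylation (MeI, K2CO3, DMF) should give methyl 2-methoxy-4-(methoxymethoxy)-3-(3-methylbut-2-enyl)benzoate F2. The sodium enolate of 12 (NaH, THF, reflux) is then acylated by F2 and, after buffered work-up, the route is rejoined at 18.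

Step 2 (Claisen rearrangement). Part of the allyl group may migrate to C-5, or the hydroxy aldehyde may degrade at 200 °C. The fallback uses direct C-alkylation of the phenoxide in place of the sigmatropic shift and the metathesis. It sets out from 1: 1-bromo-3-methylbut-2-ene in aqueous KOH at rt should alkylate the doubly activated C-3 and give 2,4-dihydroxy-3-(3-methylbut-2-enyl)benzaldehyde F3, which is separated by chromatography from C-5 and O-alkylated isomers. Selective protection (MOMCl, K2CO3, acetone) should give 2-hydroxy-4-(methoxymethoxy)-3-(3-methylbut-2-enyl)benzaldehyde F4, and methylation (MeI, K2CO3, DMF) rejoins the route at 9.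

**Further compounds**

F0 | step 10 | none | none
F1 | step 9 | 2-methoxy-4-(methoxymethoxy)-3-(3-methylbut-2-enyl)benzoic acid | OC(=O)c1ccc(OCOC)c(CC=C(C)C)c1OC
F2 | step 9 | methyl 2-methoxy-4-(methoxymethoxy)-3-(3-methylbut-2-enyl)benzoate | COC(=O)c1ccc(OCOC)c(CC=C(C)C)c1OC
F3 | step 2 | 2,4-dihydroxy-3-(3-methylbut-2-enyl)benzaldehyde | O=Cc1ccc(O)c(CC=C(C)C)c1O
F4 | step 2 | 2-hydroxy-4-(methoxymethoxy)-3-(3-methylbut-2-enyl)benzaldehyde | O=Cc1ccc(OCOC)c(CC=C(C)C)c1O
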